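**Plan**
1. Retrosynthetic cuts, in order: (i) the three MOM ethers and the oxidation level of the ester carbon (CO2Me ⇐ CH2OH); (ii) the bond between the ketone carbon and the ring A carbon flanked by the ester and the methoxy group, by a retro anionic homo-Fries (1,4 O→C aroyl) shift; (iii) the benzyl ester C–O bond, giving a ring A bromobenzyl alcohol (4) and a ring B acid (9).
2. Enabling feature: in ring A the ester carbon is ortho to the ketone-bearing carbon. At the CH2–O level this carbon and its oxygen tether the ring B acyl carbon, so the ring A carbanion reaches it through a five-membered cyclic transition state. This overcomes the crowding of the tetra-ortho-substituted diaryl ketone.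
3. Forward: ring A piece from methyl 3-hydroxy-5-methoxybenzoate (para-bromination, MOM, reduction); ring B piece from orcinol (bis-MOM, chlorination, ortho-lithiation/CO2); Mitsunobu esterification joins them; Br/Li exchange triggers the acyl shift; the tether carbon is then oxidised to CO2Me and the MOM groups are removed.
4. No ring is built: both benzene rings are bought, and the only ring closed is the transient oxolane of a lithium hemiketal in the key step.
5. Stereochemistry: none has to be set (see remark).

Key step: step 8

Remark on the chemistry: the target has no stereocentre and the diaryl ketone axis carries no descriptor and is taken as freely rotating, so the compound is achiral and the route needs no enantiocontrol.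

**Step 1**
Reactants: 1 methyl 3-hydroxy-5-methoxybenzoate
Product: 2 methyl 2-bromo-5-hydroxy-3-methoxybenzoate
Conditions: NBS (1.0 equiv), MeCN, −20 → 0 °C
Reagents that add atoms: N-bromosuccinimide, O=C1CCC(=O)N1Br
Why: Electrophilic aromatic bromination: the free hydroxyl is the strongest director and NBS in MeCN should brominate the phenol at its para position, the carbon between the ester and the methoxy group, which the methoxy group activates as well.

**Step 2**
Reactants: 2 methyl 2-bromo-5-hydroxy-3-methoxybenzoate
Product: 3 methyl 2-bromo-3-methoxy-5-(methoxymethoxy)benzoate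
Conditions: MOMCl, i-Pr2NEt, CH2Cl2, 0 °C → rt
Reagents that add atoms: chloromethyl methyl ether, COCCl
Why: O-Alkylation of the phenol with the reactive α-chloro ether (MOM protection) makes this oxygen inert to the later organolithium steps.

**Step 3**
Reactants: 3 methyl 2-bromo-3-methoxy-5-(methoxymethoxy)benzoate
Product: 4 [2-bromo-3-methoxy-5-(methoxymethoxy)phenyl]methanol
Conditions: DIBAL-H (2.5 equiv), CH2Cl2, −78 → 0 °C; aq. Rochelle salt
Reagents that add atoms: none
Why: DIBAL-H reduction of the ester to the primary alcohol should leave the aryl bromide and the MOM acetal untouched at low temperature.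

**Step 4**
Reactants: 5 orcinol (5-methylbenzene-1,3-diol)
Product: 6 1,3-bis(methoxymethoxy)-5-methylbenzene
Conditions: MOMCl (2.4 equiv), i-Pr2NEt, CH2Cl2, 0 °C → rt
Reagents that add atoms: chloromethyl methyl ether, COCCl
Why: Double MOM protection of the resorcinol gives two ether groups that later direct the lithiation to the carbon between them.

**Step 5**
Reactants: 6 1,3-bis(methoxymethoxy)-5-methylbenzene
Product: 7 2-chloro-1,5-bis(methoxymethoxy)-3-methylbenzene
Conditions: NCS (1.0 equiv), DMF, rt
Reagents that add atoms: N-chlorosuccinimide, O=C1CCC(=O)N1Cl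
Why: Electrophilic aromatic chlorination under neutral conditions should take place at one of the two equivalent positions ortho to one OMOM group and para to the other, because the position between the two OMOM groups is shielded.

**Step 6**
Reactants: 7 2-chloro-1,5-bis(methoxymethoxy)-3-methylbenzene
Product: 9 3-chloro-2,6-bis(methoxymethoxy)-4-methylbenzoic acid, via aryllithium 8 (not isolated)
Conditions: n-BuLi (1.1 equiv), THF, −20 → 0 °C; CO2 (g), −78 °C → rt; 1 M HCl to pH 3–4 at 0 °C
Reagents that add atoms: carbon dioxide, O=C=O
Why: Directed ortho-metalation at the C–H flanked by two MOM ethers (the most acidic and best coordinated site, with no hydrogen ortho to chlorine so that no aryne can form) is followed by carboxylation of the aryllithium.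

**Step 7**
Reactants: 4 [2-bromo-3-methoxy-5-(methoxymethoxy)phenyl]methanol; 9 3-chloro-2,6-bis(methoxymethoxy)-4-methylbenzoic acid
Product: 10 [2-bromo-3-methoxy-5-(methoxymethoxy)phenyl]methyl 3-chloro-2,6-bis(methoxymethoxy)-4-methylbenzoate
Conditions: PPh3, DIAD, THF, 0 °C → rt
Reagents that add atoms: none
Why: Mitsunobu esterification: the carboxylate of the hindered acid attacks the activated primary benzylic carbon in an SN2 step, so the crowded acyl carbon never has to be attacked.

**Step 8**
Reactants: 10 [2-bromo-3-methoxy-5-(methoxymethoxy)phenyl]methyl 3-chloro-2,6-bis(methoxymethoxy)-4-methylbenzoate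
Product: 13 [3-chloro-2,6-bis(methoxymethoxy)-4-methylphenyl][2-(hydroxymethyl)-6-methoxy-4-(methoxymethoxy)phenyl]methanone, via aryllithium 11 (not isolated), via cyclic lithium hemiketal alkoxide 12 (not isolated)
Conditions: n-BuLi (1.05 equiv), THF, −78 → −40 °C; AcOH (1.2 equiv), then H2O
Reagents that add atoms: none
Why: Bromine–lithium exchange at the ring A carbon between the benzylic carbon and the methoxy group should be faster at −78 °C than addition of n-BuLi to the ester, whose carbonyl is shielded by two ortho OMOM groups; aryllithium 11 then attacks that carbonyl through a five-membered cyclic transition state to give the cyclic lithium hemiketal alkoxide 12, which opens to the ketone and the benzylic alkoxide on collapse or on quench. The closest known reaction type is the anionic homo-Fries rearrangement (1,4 O→C acyl shift of an ortho-lithiated benzyl ester), a reaction type that has delivered tetra-ortho-substituted benzophenones. The transient oxolane ring of 12 closes in a 5-exo-trig mode and is not kept. No stereocentre appears in the product; the hemiketal carbon of 12 is racemic and is lost on ring opening. The step needs chemoselectivity (exchange before carbonyl addition, no attack on the aryl chloride, no second addition to the new ketone), and the substrate secures it by the steric shielding of the ester, the inertness of the aryl C–Cl bond to n-BuLi at low temperature, and the masking of the ketone as alkoxide 12 until the quench.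

**Step 9**
Reactants: 13 [3-chloro-2,6-bis(methoxymethoxy)-4-methylphenyl][2-(hydroxymethyl)-6-methoxy-4-(methoxymethoxy)phenyl]methanone
Product: 14 2-[3-chloro-2,6-bis(methoxymethoxy)-4-methylbenzoyl]-3-methoxy-5-(methoxymethoxy)benzaldehyde
Conditions: Dess–Martin periodinane, pyridine, CH2Cl2, 0 °C → rt
Reagents that add atoms: none
Why: Dess–Martin oxidation of the primary benzylic alcohol to the aldehyde runs under buffered, nearly neutral conditions that the MOM ethers tolerate, and ring–chain tautomerism of 13 does not interfere because only the open form can be oxidised.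

**Step 10**
Reactants: 14 2-[3-chloro-2,6-bis(methoxymethoxy)-4-methylbenzoyl]-3-methoxy-5-(methoxymethoxy)benzaldehyde
Product: 15 2-[3-chloro-2,6-bis(methoxymethoxy)-4-methylbenzoyl]-3-methoxy-5-(methoxymethoxy)benzoic acid
Conditions: NaClO2, NaH2PO4, 2-methyl-2-butene (excess), t-BuOH/H2O, 0 °C → rt
Reagents that add atoms: sodium chlorite, [Na+].[O-]Cl=O
Why: Pinnick oxidation of the aldehyde to the carboxylic acid, in which 2-methyl-2-butene traps the hypochlorous acid and so protects the electron-rich rings from chlorination.

**Step 11**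
Reactants: 15 2-[3-chloro-2,6-bis(methoxymethoxy)-4-methylbenzoyl]-3-methoxy-5-(methoxymethoxy)benzoic acid
Product: 16 methyl 2-[3-chloro-2,6-bis(methoxymethoxy)-4-methylbenzoyl]-3-methoxy-5-(methoxymethoxy)benzoate
Conditions: MeI, K2CO3, DMF, rt
Reagents that add atoms: iodomethane, CI
Why: O-Alkylation of the carboxylate with iodomethane (SN2) should give the normal methyl ester rather than the pseudo-ester, needs no attack on the hindered carbonyl, and meets no free phenol.

**Step 12**
Reactants: 16 methyl 2-[3-chloro-2,6-bis(methoxymethoxy)-4-methylbenzoyl]-3-methoxy-5-(methoxymethoxy)benzoate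
Product: 17 monochlorosulochrin, methyl 2-(3-chloro-2,6-dihydroxy-4-methylbenzoyl)-5-hydroxy-3-methoxybenzoate
Conditions: 3 M HCl in MeOH, rt → 40 °C
Reagents that add atoms: none
Why: Acid-catalysed acetal exchange (MOM cleavage) in methanol frees the three phenols, while the aryl methyl ether, the aryl chloride and the ketone are inert and the methyl ester can only exchange with methanol into itself.

**Compound list**
1 | methyl 3-hydroxy-5-methoxybenzoate | COC(=O)c1cc(O)cc(OC)c1 | starting material
2 | methyl 2-bromo-5-hydroxy-3-methoxybenzoate | COC(=O)c1cc(O)cc(OC)c1Br | intermediate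
3 | methyl 2-bromo-3-methoxy-5-(methoxymethoxy)benzoate | COC(=O)c1cc(OCOC)cc(OC)c1Br | intermediate
4 | [2-bromo-3-methoxy-5-(methoxymethoxy)phenyl]methanol | OCc1cc(OCOC)cc(OC)c1Br | intermediate
5 | orcinol (5-methylbenzene-1,3-diol) | Cc1cc(O)cc(O)c1 | starting material
6 | 1,3-bis(methoxymethoxy)-5-methylbenzene | Cc1cc(OCOC)cc(OCOC)c1 | intermediate
7 | 2-chloro-1,5-bis(methoxymethoxy)-3-methylbenzene | Cc1cc(OCOC)cc(OCOC)c1Cl | intermediate
8 | [3-chloro-2,6-bis(methoxymethoxy)-4-methylphenyl]lithium | [Li]c1c(OCOC)cc(C)c(Cl)c1OCOC | intermediate (not isolated)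
9 | 3-chloro-2,6-bis(methoxymethoxy)-4-methylbenzoic acid | Cc1cc(OCOC)c(C(=O)O)c(OCOC)c1Cl | intermediate
10 | [2-bromo-3-methoxy-5-(methoxymethoxy)phenyl]methyl 3-chloro-2,6-bis(methoxymethoxy)-4-methylbenzoate | COCOc1cc(COC(=O)c2c(OCOC)cc(C)c(Cl)c2OCOC)c(Br)c(OC)c1 | intermediate
11 | aryllithium from 10 (lithium in place of bromine on ring A) | COCOc1cc(COC(=O)c2c(OCOC)cc(C)c(Cl)c2OCOC)c([Li])c(OC)c1 | intermediate (not isolated)
12 | lithium 1-[3-chloro-2,6-bis(methoxymethoxy)-4-methylphenyl]-7-methoxy-5-(methoxymethoxy)-1,3-dihydro-2-benzofuran-1-olate (racemic) | [Li+].[O-]C1(c2c(OCOC)cc(C)c(Cl)c2OCOC)OCc2cc(OCOC)cc(OC)c21 | intermediate (not isolated)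
13 | [3-chloro-2,6-bis(methoxymethoxy)-4-methylphenyl][2-(hydroxymethyl)-6-methoxy-4-(methoxymethoxy)phenyl]methanone | COCOc1cc(CO)c(C(=O)c2c(OCOC)cc(C)c(Cl)c2OCOC)c(OC)c1 | intermediate
14 | 2-[3-chloro-2,6-bis(methoxymethoxy)-4-methylbenzoyl]-3-methoxy-5-(methoxymethoxy)benzaldehyde | COCOc1cc(C=O)c(C(=O)c2c(OCOC)cc(C)c(Cl)c2OCOC)c(OC)c1 | intermediate
15 | 2-[3-chloro-2,6-bis(methoxymethoxy)-4-methylbenzoyl]-3-methoxy-5-(methoxymethoxy)benzoic acid | COCOc1cc(C(=O)O)c(C(=O)c2c(OCOC)cc(C)c(Cl)c2OCOC)c(OC)c1 | intermediate
16 | methyl 2-[3-chloro-2,6-bis(methoxymethoxy)-4-methylbenzoyl]-3-methoxy-5-(methoxymethoxy)benzoate | COCOc1cc(C(=O)OC)c(C(=O)c2c(OCOC)cc(C)c(Cl)c2OCOC)c(OC)c1 | intermediate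
17 | monochlorosulochrin, methyl 2-(3-chloro-2,6-dihydroxy-4-methylbenzoyl)-5-hydroxy-3-methoxybenzoate | COC(=O)c1cc(O)cc(OC)c1C(=O)c1c(O)cc(C)c(Cl)c1O | target

**Step count**
Total: 12 steps. Longest linear sequence: 9 steps (steps 1–3 or 4–6, then 7–12).

**Steps most likely to fail**

Step 8. The intramolecular acyl transfer onto the doubly ortho-shielded carbonyl may be too slow, so that the aryllithium is protonated or butyllithium reacts elsewhere in the molecule. The fallback joins the rings by an intermolecular aryllithium–aldehyde addition and sets out from 4 and 7, returning at 13. Alcohol 4 would be silylated (TBSCl, imidazole, DMF) to tert-butyl{[2-bromo-3-methoxy-5-(methoxymethoxy)phenyl]methoxy}dimethylsilane F1. Chloroarene 7 would be lithiated as in step 6 and quenched with DMF to give 3-chloro-2,6-bis(methoxymethoxy)-4-methylbenzaldehyde F2. Br/Li exchange of F1 (n-BuLi, THF, −78 °C) and addition to F2 should give the racemic diaryl carbinol [2-({[tert-butyl(dimethyl)silyl]oxy}methyl)-6-methoxy-4-(methoxymethoxy)phenyl][3-chloro-2,6-bis(methoxymethoxy)-4-methylphenyl]methanol F3. Dess–Martin oxidation would give the ketone [2-({[tert-butyl(dimethyl)silyl]oxy}methyl)-6-methoxy-4-(methoxymethoxy)phenyl][3-chloro-2,6-bis(methoxymethoxy)-4-methylphenyl]methanone F4, and TBAF in THF would then free the alcohol 13.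

Step 1. Bromination may take place para to the methoxy group, between the two oxygens, or twice. The fallback fixes the site by directed metalation and sets out from 1, returning at 4. Phenol 1 would be silylated (TIPSCl, imidazole, DMF) to methyl 3-methoxy-5-[(triisopropylsilyl)oxy]benzoate F5 and reduced with DIBAL-H to {3-methoxy-5-[(triisopropylsilyl)oxy]phenyl}methanol F6. With n-BuLi (2.2 equiv) the lithium alkoxide and the methoxy group should jointly direct lithiation to the carbon between them, while the bulky silyl ether shields the other two ring positions. A quench with 1,2-dibromotetrachloroethane would give {2-bromo-3-methoxy-5-[(triisopropylsilyl)oxy]phenyl}methanol F7. TBAF would give 4-bromo-3-(hydroxymethyl)-5-methoxyphenol F8, and phenol-selective alkylation (MOMCl, K2CO3, acetone) would give 4.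

Step 5. Chlorination may occur between the two OMOM groups or twice, or adventitious HCl may cleave a MOM group. The fallback reverses the order of carboxylation and chlorination and sets out from 6, returning at 9. Lithiation of 6 between its two OMOM groups (n-BuLi, THF, 0 °C) and carboxylation with CO2 would give the symmetrical 2,6-bis(methoxymethoxy)-4-methylbenzoic acid F9. Its two open ring positions are equivalent, so chlorination with NCS (1.0 equiv, DMF), a known reaction type for 2,6-dialkoxybenzoic acids, can give only one monochloride, which is 9.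

**Further compounds**
F1 | step 8 | tert-butyl{[2-bromo-3-methoxy-5-(methoxymethoxy)phenyl]methoxy}dimethylsilane | COCOc1cc(CO[Si](C)(C)C(C)(C)C)c(Br)c(OC)c1
F2 | step 8 | 3-chloro-2,6-bis(methoxymethoxy)-4-methylbenzaldehyde | Cc1cc(OCOC)c(C=O)c(OCOC)c1Cl
F3 | step 8 | rac-[2-({[tert-butyl(dimethyl)silyl]oxy}methyl)-6-methoxy-4-(methoxymethoxy)phenyl][3-chloro-2,6-bis(methoxymethoxy)-4-methylphenyl]methanol | COCOc1cc(CO[Si](C)(C)C(C)(C)C)c(C(O)c2c(OCOC)cc(C)c(Cl)c2OCOC)c(OC)c1
F4 | step 8 | [2-({[tert-butyl(dimethyl)silyl]oxy}methyl)-6-methoxy-4-(methoxymethoxy)phenyl][3-chloro-2,6-bis(methoxymethoxy)-4-methylphenyl]methanone | COCOc1cc(CO[Si](C)(C)C(C)(C)C)c(C(=O)c2c(OCOC)cc(C)c(Cl)c2OCOC)c(OC)c1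
F5 | step 1 | methyl 3-methoxy-5-[(triisopropylsilyl)oxy]benzoate | COC(=O)c1cc(OC)cc(O[Si](C(C)C)(C(C)C)C(C)C)c1
F6 | step 1 | {3-methoxy-5-[(triisopropylsilyl)oxy]phenyl}methanol | OCc1cc(OC)cc(O[Si](C(C)C)(C(C)C)C(C)C)c1
F7 | step 1 | {2-bromo-3-methoxy-5-[(triisopropylsilyl)oxy]phenyl}methanol | OCc1cc(O[Si](C(C)C)(C(C)C)C(C)C)cc(OC)c1Br
F8 | step 1 | 4-bromo-3-(hydroxymethyl)-5-methoxyphenol | OCc1cc(O)cc(OC)c1Br
F9 | step 5 | 2,6-bis(methoxymethoxy)-4-methylbenzoic acid | Cc1cc(OCOC)c(C(=O)O)c(OCOC)c1
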